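Amounts first, as fractions of the charge. You have one flask, followed so far in the violet run.

- violet: substrate 0.50 mM; the very flask that is asked about, followed so far
- flask: substrate 0.50 mM; time 4.0 min

- violet (time / s: isomer of the product / %, target / %): 10.0: 10, 42; 20.0: 7, 54; 50.0: 12, 38; 120: 8, 11

(scatter of a reading: 2 percentage points)

- the analysis behind the earlier runs scatters by 2 percentage points, standard deviation

1. share of isomer of the product in isomer of the product plus target at 2.0 s
2. share of isomer of the product in isomer of the product plus target at 4.0 min

Now take rates only. Over the first 10.0 s, target appears at 0.0420 s⁻¹ of the charge on average. It peaks in the readings near 20.0 s, then falls. Define the fall constant 0.0177 s⁻¹ as the apparent first-order rate of target loss, read between the last two readings.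

If the loss is first order, its rate is this constant times the target present. At 120 s that is 0.00195 s⁻¹ of the charge. On this reckoning the rate at 4.0 min is that rate times a factor 0.119, and the estimate of target there is 1.31%.

My reckoning holds the isomer of the product at its last reading, 8%. That gives a late share of 85.9%. The first two readings together give a share of 15.0%, and I carry that reading back to 2.0 s as my estimate.

The forecast differs a little from my reckoning. It says 12% (6% to 24%) at 2.0 s and 85% (68% to 95%) at 4.0 min, reading the isomer as “a stable side product formed in parallel with the target”.

The flask gives 13.3% at 2.0 s and 72.0% at 4.0 min. With the step from isomer of the product back to intermediate struck out, the late share in this flask is 95.2%. Apply the fall constant once more: from 10.8% target at 2.00 min, it gives 1.29% at 4.0 min. The flask holds more than that, 2.54%.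

    intermediate ⇌ isomer of the product (K = 2.54, k = 0.0132 s⁻¹)
    target → over-reaction product (k = 0.0203 s⁻¹)
    2 substrate → homo dimer (k = 132 M⁻¹ s⁻¹)
    intermediate ⇌ target (K = 10.4, k = 0.0879 s⁻¹)
    substrate → intermediate (k = 0.938 s⁻¹)

Take the neighbour flask with 0.12 mM substrate. Taken as first order, the fall constant contains no charge, so you keep the factor 0.119 and expect the share of the asked flask, 72.0%. The computed share in the neighbour flask is 72.0%.

The data are calculated on assumed constants, and the scatter is random.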